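The lactone is numbered O1, C2(=O), C3–C6, with the side chain running from C7. The dihydropyranone is opened at C3–C2 and O1–C6, so that C2 with both oxygens becomes carbon dioxide. The key step exploits the cis C3=C4 bond of the ring and the 1,3-relationship between the ring oxygen on C6 and the C8 hydroxyl. A (Z)-vinyllithium at C3 captures CO2; the new carboxylate then opens, with inversion at C6, a six-membered cyclic sulfate spanning C6 and C8. This closes the lactone and uncovers the C8 oxygen in one flask. The precursor is an acyclic (Z)-iodoalkene carrying this anti-diol sulfate, assembled by a 1,5-anti boron aldol and a 1,3-anti reduction.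

Key step: step 10

Remark: the CIP descriptors of C8 and C10 change along the route only because substituent priorities change. The SMILES show that no configured carbon other than C6 (step 10) is inverted.

Step 1
Reactants: 1 hexadecanal; 2 allylmagnesium bromide
Product: 4 (R)-nonadec-1-en-4-ol, via homoallyl borinate 3 (not isolated)
Conditions: (−)-Ipc2BOMe, allylMgBr, Et2O, 0 °C to rt; then 1, −78 °C; NaOH, H2O2, 0 °C to rt
Reagents that add atoms: none
Why: Brown allylation: the B-allyldiisopinocampheylborane made in the flask from the (+)-α-pinene-derived methoxyborane should add through a closed chair transition state to the Si face of the unbranched aldehyde, which sets C12 as R, and oxidative work-up frees the alcohol from borinate 3.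

Step 2
Reactants: 4 (R)-nonadec-1-en-4-ol; 5 but-3-en-2-one
Product: 6 (3E,6R)-6-hydroxyhenicos-3-en-2-one
Conditions: second-generation Hoveyda–Grubbs catalyst (3 mol %), 5 (3 equiv), CH2Cl2, 40 °C
Reagents that add atoms: none
Why: Olefin cross-metathesis of a terminal alkene with an electron-poor enone should favour the cross product and the E enone, with loss of ethene and without touching C12.

Step 3
Reactants: 6 (3E,6R)-6-hydroxyhenicos-3-en-2-one; 7 acetaldehyde
Product: 9 1-[(2R,4R,6R)-2-methyl-6-pentadecyl-1,3-dioxan-4-yl]propan-2-one, via hemiacetal 8 (not isolated)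
Conditions: Bi(NO3)3·5H2O (10 mol %), MeCHO (5 equiv), CH2Cl2, rt
Reagents that add atoms: none
Why: Hemiacetal formation followed by intramolecular oxa-Michael addition to the enone is reversible, so the all-equatorial 2,4,6-cis dioxane should prevail, which places the new C10 oxygen syn to C12.

Step 4
Reactants: 10 4-(trimethylsilyl)but-3-yn-1-ol
Product: 11 4-(trimethylsilyl)but-3-ynal
Conditions: Dess–Martin periodinane, NaHCO3, CH2Cl2, 0 °C; used at once without purification
Reagents that add atoms: none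
Why: Dess–Martin oxidation under buffered conditions should give the β,γ-alkynyl aldehyde without the acid or base that would isomerise it to the allenyl aldehyde.

Step 5
Reactants: 9 1-[(2R,4R,6R)-2-methyl-6-pentadecyl-1,3-dioxan-4-yl]propan-2-one; 11 4-(trimethylsilyl)but-3-ynal
Product: 14 (4R)-4-hydroxy-1-[(2R,4R,6R)-2-methyl-6-pentadecyl-1,3-dioxan-4-yl]-7-(trimethylsilyl)hept-6-yn-2-one, via boron enolate 12 (not isolated), via boron aldolate 13 (not isolated)
Conditions: (c-Hex)2BCl, Et3N, Et2O, 0 °C; then 11, −78 to −20 °C; H2O2, MeOH, pH 7 buffer, 0 °C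
Reagents that add atoms: none
Why: Boron aldol addition of the kinetic methyl-side enolate of a β-alkoxy methyl ketone is expected to show 1,5-anti induction through a boat transition state in which the aldehyde C–H contacts the β-oxygen of the dioxane, which sets the new C6 carbinol as R, anti to the C10 oxygen.

Step 6
Reactants: 14 (4R)-4-hydroxy-1-[(2R,4R,6R)-2-methyl-6-pentadecyl-1,3-dioxan-4-yl]-7-(trimethylsilyl)hept-6-yn-2-one
Product: 16 (2S,4R)-1-[(2R,4S,6R)-2-methyl-6-pentadecyl-1,3-dioxan-4-yl]-7-(trimethylsilyl)hept-6-yne-2,4-diol, via alkoxyborohydride 15 (not isolated)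
Conditions: Me4NBH(OAc)3, MeCN/AcOH (1:1), −30 °C
Reagents that add atoms: none
Why: Evans–Saksena reduction: the C6 hydroxyl exchanges onto boron and delivers hydride intramolecularly through a chair transition state, which should give the 1,3-anti diol, so that the new C8 carbinol is anti to C6 and syn to C10 as in the target.

Step 7
Reactants: 16 (2S,4R)-1-[(2R,4S,6R)-2-methyl-6-pentadecyl-1,3-dioxan-4-yl]-7-(trimethylsilyl)hept-6-yne-2,4-diol
Product: 17 (2S,4R)-7-iodo-1-[(2R,4S,6R)-2-methyl-6-pentadecyl-1,3-dioxan-4-yl]hept-6-yne-2,4-diol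
Conditions: N-iodosuccinimide, AgNO3 (20 mol %), DMF, rt, dark
Reagents that add atoms: N-iodosuccinimide, O=C1CCC(=O)N1I
Why: Silver-catalysed iododesilylation of a trimethylsilylalkyne through the silver acetylide should give the 1-iodoalkyne directly and leave the diol, the acetal and all stereocentres untouched.

Step 8
Reactants: 17 (2S,4R)-7-iodo-1-[(2R,4S,6R)-2-methyl-6-pentadecyl-1,3-dioxan-4-yl]hept-6-yne-2,4-diol
Product: 18 (2S,4R,6Z)-7-iodo-1-[(2R,4S,6R)-2-methyl-6-pentadecyl-1,3-dioxan-4-yl]hept-6-ene-2,4-diol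
Conditions: 2-nitrobenzenesulfonyl hydrazide, Et3N, THF/i-PrOH, rt
Reagents that add atoms: none
Why: Diimide reduction transfers two hydrogens to the same face of the iodoalkyne in a concerted step, which should give only the (Z)-iodoalkene without cleaving the C–I bond.

Step 9
Reactants: 18 (2S,4R,6Z)-7-iodo-1-[(2R,4S,6R)-2-methyl-6-pentadecyl-1,3-dioxan-4-yl]hept-6-ene-2,4-diol
Product: 20 (4R,6R)-4-[(2Z)-3-iodoprop-2-en-1-yl]-6-{[(2R,4R,6R)-2-methyl-6-pentadecyl-1,3-dioxan-4-yl]methyl}-1,3,2-dioxathiane 2,2-dioxide, via disodium dialkoxide 19 (not isolated)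
Conditions: NaH (2.2 equiv), THF, −20 °C; then 1,1'-sulfonyldiimidazole, −40 to 0 °C
Reagents that add atoms: 1,1'-sulfonyldiimidazole, O=S(=O)(n1ccnc1)n1ccnc1
Why: Cyclic sulfate formation from a 1,3-diol by two successive sulfonyl transfers to the alkoxides should close the six-membered ring without touching a carbon stereocentre, and it avoids the RuO4 oxidation of a cyclic sulfite, which would attack the iodoalkene.

Step 10
Reactants: 20 (4R,6R)-4-[(2Z)-3-iodoprop-2-en-1-yl]-6-{[(2R,4R,6R)-2-methyl-6-pentadecyl-1,3-dioxan-4-yl]methyl}-1,3,2-dioxathiane 2,2-dioxide; 21 carbon dioxide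
Product: 25 (6S)-6-{(2R)-2-hydroxy-3-[(2R,4S,6R)-2-methyl-6-pentadecyl-1,3-dioxan-4-yl]propyl}-5,6-dihydro-2H-pyran-2-one, via vinyllithium 22 (not isolated), via lithium carboxylate 23 (not isolated), via lactone lithium sulfate 24 (not isolated)
Conditions: t-BuLi (2.1 equiv), Et2O/pentane, −100 °C; CO2, −100 to −78 °C; THF, −78 °C to rt; then H2SO4 (cat.), H2O (2 equiv), THF, rt
Reagents that add atoms: none
Why: Iodine–lithium exchange, which at −100 °C should outrun any attack of t-BuLi on the sulfate, gives the configurationally stable (Z)-alkenyllithium 22, and its addition to CO2 (carboxylation of an organolithium) forms the C3–C2 bond and brings in C2 with both oxygens as carboxylate 23. On warming, one carboxylate oxygen displaces the sulfate oxygen at C6 in an intramolecular SN2 reaction, the known opening of cyclic sulfates by carboxylates, which forms the O1–C6 bond and closes the δ-lactone in a 6-exo-tet mode. C6 is the only stereocentre made here and is controlled by stereospecific inversion of the R-configured sulfate carbon laid down in steps 5 and 6, which turns the anti C6/C8 pair into the syn pair of the target; C8 keeps its configuration because only its O–S bond is cleaved in the final hydrolysis of 24. The step needs chemoselectivity (exchange before attack on the sulfate), secured by the rate of exchange at low temperature and by immediate trapping with CO2, and regioselectivity for C6 over C8, secured by ring size, since attack at C8 would need an eight-membered ring. The Z geometry of C3=C4, retained through exchange and carboxylation, is what brings the carboxylate within reach of C6. Catalytic H2SO4 with a little water then cleaves the monoalkyl sulfate without touching the ethylidene acetal.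

Step 11
Reactants: 25 (6S)-6-{(2R)-2-hydroxy-3-[(2R,4S,6R)-2-methyl-6-pentadecyl-1,3-dioxan-4-yl]propyl}-5,6-dihydro-2H-pyran-2-one
Product: 26 (6S)-6-[(2R,4R,6R)-2,4,6-trihydroxyhenicosyl]-5,6-dihydro-2H-pyran-2-one
Conditions: 2 M aq. HCl, THF, 40 °C
Reagents that add atoms: none
Why: Acid hydrolysis of the ethylidene acetal should release the C10 and C12 hydroxyls and acetaldehyde, while the unsaturated δ-lactone and the four stereocentres are expected to tolerate aqueous acid at this temperature.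

Compound list
1 | hexadecanal | CCCCCCCCCCCCCCCC=O | starting material
2 | allylmagnesium bromide | C=CC[Mg]Br | starting material
3 | (R)-nonadec-1-en-4-yl diisopinocampheylborinate (isopinocampheyl groups from (+)-α-pinene) | CCCCCCCCCCCCCCC[C@@H](OB([C@@H]1C[C@@H]2C[C@@H](C2(C)C)[C@H]1C)[C@@H]1C[C@@H]2C[C@@H](C2(C)C)[C@H]1C)CC=C | intermediate
4 | (R)-nonadec-1-en-4-ol | CCCCCCCCCCCCCCC[C@@H](O)CC=C | intermediate
5 | but-3-en-2-one (methyl vinyl ketone) | CC(=O)C=C | starting material
6 | (3E,6R)-6-hydroxyhenicos-3-en-2-one | CCCCCCCCCCCCCCC[C@@H](O)C/C=C/C(C)=O | intermediate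
7 | acetaldehyde | CC=O | starting material
8 | (3E,6R)-6-(1-hydroxyethoxy)henicos-3-en-2-one (hemiacetal, either configuration at the hemiacetal carbon) | CCCCCCCCCCCCCCC[C@@H](OC(C)O)C/C=C/C(C)=O | intermediate
9 | 1-[(2R,4R,6R)-2-methyl-6-pentadecyl-1,3-dioxan-4-yl]propan-2-one (2,4,6-cis dioxane) | CCCCCCCCCCCCCCC[C@@H]1C[C@@H](O[C@H](C)O1)CC(C)=O | intermediate
10 | 4-(trimethylsilyl)but-3-yn-1-ol | C[Si](C)(C)C#CCCO | starting material
11 | 4-(trimethylsilyl)but-3-ynal | C[Si](C)(C)C#CCC=O | intermediate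
12 | dicyclohexylboron enolate of 9 (methyl-side enol borinate) | CCCCCCCCCCCCCCC[C@@H]1C[C@@H](O[C@H](C)O1)CC(=C)OB(C2CCCCC2)C2CCCCC2 | intermediate
13 | dicyclohexylborinate of aldol 14 at the C6 oxygen | CCCCCCCCCCCCCCC[C@@H]1C[C@@H](O[C@H](C)O1)CC(=O)C[C@H](OB(C2CCCCC2)C2CCCCC2)CC#C[Si](C)(C)C | intermediate
14 | (4R)-4-hydroxy-1-[(2R,4R,6R)-2-methyl-6-pentadecyl-1,3-dioxan-4-yl]-7-(trimethylsilyl)hept-6-yn-2-one | CCCCCCCCCCCCCCC[C@@H]1C[C@@H](O[C@H](C)O1)CC(=O)C[C@H](O)CC#C[Si](C)(C)C | intermediate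
15 | tetramethylammonium diacetoxy(hydrido)borate ester of the C6 hydroxyl of 14 | CCCCCCCCCCCCCCC[C@@H]1C[C@@H](O[C@H](C)O1)CC(=O)C[C@H](O[BH-](OC(C)=O)OC(C)=O)CC#C[Si](C)(C)C.C[N+](C)(C)C | intermediate
16 | (2S,4R)-1-[(2R,4S,6R)-2-methyl-6-pentadecyl-1,3-dioxan-4-yl]-7-(trimethylsilyl)hept-6-yne-2,4-diol (C6/C8 anti, C8/C10/C12 syn) | CCCCCCCCCCCCCCC[C@@H]1C[C@@H](O[C@H](C)O1)C[C@@H](O)C[C@H](O)CC#C[Si](C)(C)C | intermediate
17 | (2S,4R)-7-iodo-1-[(2R,4S,6R)-2-methyl-6-pentadecyl-1,3-dioxan-4-yl]hept-6-yne-2,4-diol | CCCCCCCCCCCCCCC[C@@H]1C[C@@H](O[C@H](C)O1)C[C@@H](O)C[C@H](O)CC#CI | intermediate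
18 | (2S,4R,6Z)-7-iodo-1-[(2R,4S,6R)-2-methyl-6-pentadecyl-1,3-dioxan-4-yl]hept-6-ene-2,4-diol | CCCCCCCCCCCCCCC[C@@H]1C[C@@H](O[C@H](C)O1)C[C@@H](O)C[C@H](O)C/C=C\I | intermediate
19 | disodium dialkoxide of 18 | CCCCCCCCCCCCCCC[C@@H]1C[C@@H](O[C@H](C)O1)C[C@@H]([O-])C[C@H]([O-])C/C=C\I.[Na+].[Na+] | intermediate
20 | (4R,6R)-4-[(2Z)-3-iodoprop-2-en-1-yl]-6-{[(2R,4R,6R)-2-methyl-6-pentadecyl-1,3-dioxan-4-yl]methyl}-1,3,2-dioxathiane 2,2-dioxide (trans cyclic sulfate of the C6/C8 anti-diol) | CCCCCCCCCCCCCCC[C@@H]1C[C@@H](O[C@H](C)O1)C[C@@H]2C[C@@H](C/C=C\I)OS(=O)(=O)O2 | intermediate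
21 | carbon dioxide | O=C=O | starting material
22 | (Z)-alkenyllithium from 20 (lithium in place of iodine at C3) | CCCCCCCCCCCCCCC[C@@H]1C[C@@H](O[C@H](C)O1)C[C@@H]2C[C@@H](C/C=C\[Li])OS(=O)(=O)O2 | intermediate
23 | lithium (2Z)-4-[(4R,6R)-6-{[(2R,4R,6R)-2-methyl-6-pentadecyl-1,3-dioxan-4-yl]methyl}-2,2-dioxido-1,3,2-dioxathian-4-yl]but-2-enoate | CCCCCCCCCCCCCCC[C@@H]1C[C@@H](O[C@H](C)O1)C[C@@H]2C[C@@H](C/C=C\C(=O)[O-])OS(=O)(=O)O2.[Li+] | intermediate
24 | lithium salt of the C8 sulfate monoester of lactone 25 | CCCCCCCCCCCCCCC[C@@H]1C[C@@H](O[C@H](C)O1)C[C@@H](OS(=O)(=O)[O-])C[C@@H]2CC=CC(=O)O2.[Li+] | intermediate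
25 | (6S)-6-{(2R)-2-hydroxy-3-[(2R,4S,6R)-2-methyl-6-pentadecyl-1,3-dioxan-4-yl]propyl}-5,6-dihydro-2H-pyran-2-one | CCCCCCCCCCCCCCC[C@@H]1C[C@@H](O[C@H](C)O1)C[C@@H](O)C[C@@H]2CC=CC(=O)O2 | intermediate
26 | (6S)-6-[(2R,4R,6R)-2,4,6-trihydroxyhenicosyl]-5,6-dihydro-2H-pyran-2-one | CCCCCCCCCCCCCCC[C@@H](O)C[C@@H](O)C[C@@H](O)C[C@@H]1CC=CC(=O)O1 | target

Total step count: 11. Longest linear sequence: 10 steps (steps 1, 2, 3, 5, 6, 7, 8, 9, 10, 11); step 4 is a one-step side branch.

Steps most likely to fail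

Step 10. The organolithium chemistry may not survive next to the cyclic sulfate: t-BuLi or the alkenyllithium may attack sulfur or carbon of the sulfate before carboxylation, and the lithium iodide formed may open the sulfate and erode the configuration at C6 by double inversion. The fallback makes the C3–C2 bond by palladium acyl chemistry instead of an organolithium. It sets out from 20: hydroxycarbonylation of the iodoalkene (Pd(OAc)2, 1,1'-bis(diphenylphosphino)ferrocene, CO 1 atm, H2O, i-Pr2NEt, THF, 50 °C) should give the (Z)-enoic acid cyclic sulfate F1. Its ammonium carboxylate should open the sulfate at C6 in the same 6-exo-tet manner to the lactone hydrogen sulfate F2. Hydrolysis (H2SO4 cat., H2O, THF, rt) comes back to the route at 25.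

Step 9. Sulfonyl transfer under basic conditions may fail through loss of HI from the (Z)-iodoalkene by the alkoxides or through intermolecular sulfate formation (oligomers). The fallback builds the sulfate before the C=C bond exists, by the two-stage sulfite route. It sets out from 17: SOCl2 and pyridine (CH2Cl2, 0 °C) should give the cyclic sulfite F3. RuCl3 (cat.) with NaIO4 (MeCN/CCl4/H2O, 0 °C) should oxidise it to the iodoalkynyl cyclic sulfate F4. Diimide reduction without amine (2-nitrobenzenesulfonyl hydrazide, THF/i-PrOH, rt) comes back to the route at 20.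

Step 5. The aldehyde 11 may isomerise to the allenyl aldehyde under the amine, and facial selectivity may be poor if the acetal oxygen induces less 1,5-anti bias than an ether oxygen. The fallback takes C6 from the chiral pool and makes the C7–C8 bond by dithiane alkylation. It sets out from 4 and comes back to the route at 14.
- Cross-metathesis of 4 with acrolein (second-generation Hoveyda–Grubbs catalyst) should give (2E,5R)-5-hydroxyicos-2-enal F5.
- The same bismuth-mediated acetalisation with acetaldehyde should give 2-[(2R,4R,6R)-2-methyl-6-pentadecyl-1,3-dioxan-4-yl]acetaldehyde F6.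
- 1,3-Propanedithiol with MgBr2·OEt2 should give the dithiane F7.
- Separately, (R)-epichlorohydrin is opened by lithium (trimethylsilyl)acetylide with BF3·OEt2 to (R)-1-chloro-5-(trimethylsilyl)pent-4-yn-2-ol F8, which is closed with NaH to trimethyl{3-[(2R)-oxiran-2-yl]prop-1-yn-1-yl}silane F9.
- Lithiated F7 (t-BuLi, THF/HMPA, −78 °C) should open F9 at its CH2 terminus to the dithiane alcohol F10.
- Dithiane hydrolysis (MeI, CaCO3, aq. MeCN) gives 14.

Further compounds
F1 | step 10 | (2Z)-4-[(4R,6R)-6-{[(2R,4R,6R)-2-methyl-6-pentadecyl-1,3-dioxan-4-yl]methyl}-2,2-dioxido-1,3,2-dioxathian-4-yl]but-2-enoic acid | CCCCCCCCCCCCCCC[C@@H]1C[C@@H](O[C@H](C)O1)C[C@@H]2C[C@@H](C/C=C\C(=O)O)OS(=O)(=O)O2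
F2 | step 10 | hydrogen sulfate of lactone 25 at the C8 oxygen | CCCCCCCCCCCCCCC[C@@H]1C[C@@H](O[C@H](C)O1)C[C@@H](OS(=O)(=O)O)C[C@@H]2CC=CC(=O)O2
F3 | step 9 | cyclic sulfite of diol 17 (1,3,2-dioxathiane 2-oxide, either configuration at sulfur) | CCCCCCCCCCCCCCC[C@@H]1C[C@@H](O[C@H](C)O1)C[C@@H]2C[C@@H](CC#CI)OS(=O)O2
F4 | step 9 | (4R,6R)-4-(3-iodoprop-2-yn-1-yl)-6-{[(2R,4R,6R)-2-methyl-6-pentadecyl-1,3-dioxan-4-yl]methyl}-1,3,2-dioxathiane 2,2-dioxide | CCCCCCCCCCCCCCC[C@@H]1C[C@@H](O[C@H](C)O1)C[C@@H]2C[C@@H](CC#CI)OS(=O)(=O)O2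
F5 | step 5 | (2E,5R)-5-hydroxyicos-2-enal | CCCCCCCCCCCCCCC[C@@H](O)C/C=C/C=O
F6 | step 5 | 2-[(2R,4R,6R)-2-methyl-6-pentadecyl-1,3-dioxan-4-yl]acetaldehyde | CCCCCCCCCCCCCCC[C@@H]1C[C@@H](O[C@H](C)O1)CC=O
F7 | step 5 | 2-{[(2R,4R,6R)-2-methyl-6-pentadecyl-1,3-dioxan-4-yl]methyl}-1,3-dithiane | CCCCCCCCCCCCCCC[C@@H]1C[C@@H](O[C@H](C)O1)CC2SCCCS2
F8 | step 5 | (R)-1-chloro-5-(trimethylsilyl)pent-4-yn-2-ol | C[Si](C)(C)C#CC[C@@H](O)CCl
F9 | step 5 | trimethyl{3-[(2R)-oxiran-2-yl]prop-1-yn-1-yl}silane | C[Si](C)(C)C#CC[C@@H]1CO1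
F10 | step 5 | (2R)-1-(2-{[(2R,4R,6R)-2-methyl-6-pentadecyl-1,3-dioxan-4-yl]methyl}-1,3-dithian-2-yl)-5-(trimethylsilyl)pent-4-yn-2-ol | CCCCCCCCCCCCCCC[C@@H]1C[C@@H](O[C@H](C)O1)CC2(C[C@H](O)CC#C[Si](C)(C)C)SCCCS2
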